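**Retrosynthetic overview**
- Target ⇒ spiro vinyl epoxide + angelic acid: a Pd(0) allylic 1,4-opening gives the primary angelate, the ring C=C and the allylic OH in one operation; the α-methylene group comes from the lactone enolate (Mannich/elimination).
- cis-γ-Lactone ⇒ spiro cyclopentanone: α-alkylation with bromoacetate, then cis-selective ketone reduction and lactonisation.
- Key step: the spiro cyclopentane ring ⇒ Pd–trimethylenemethane [3+2] cycloaddition onto an α-methylene cyclohexanone, which sets the quaternary spiro centre anti to the neighbouring methyl.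
- α-Methylene ketone ⇒ quinic-acid-derived acetonide enone by anti cuprate addition and Mannich/elimination; the acetonide oxygen β to the ketone is later eliminated and returned as the trans OH by nucleophilic epoxidation.
- Ring order: cyclohexane (bought in (−)-quinic acid) → spiro cyclopentane ([3+2]) → γ-lactone (last). All stereocentres are relayed from quinic acid C-4.

Assumption: the target is the single enantiomer drawn, with a (Z)-2-methylbut-2-enoate (angelate) ester; reagents and the three achiral building blocks are commercial.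

**Step 1**
Reactants: 1 (−)-quinic acid
Product: 2 3,4-O-isopropylidene-1,5-quinide
Conditions: Me2C(OMe)2, acetone, TsOH (cat.), reflux
Reagents that add atoms: 2,2-dimethoxypropane CC(C)(OC)OC
Why: Acid-catalysed ketalisation of the cis-3,4-diol and lactonisation of the carboxyl onto the cis 5-OH, with no stereocentre touched.

**Step 2**
Reactants: 2 3,4-O-isopropylidene-1,5-quinide
Product: 3 1-(hydroxymethyl)-3,4-O-isopropylidenecyclohexane-1,3,4,5-tetrol
Conditions: NaBH4, EtOH, 0 °C → rt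
Reagents that add atoms: none
Why: Borohydride reduction of the strained bicyclic lactone to the primary alcohol exposes a 1,2-diol at C-1 while the ketal and all stereocentres stay intact.

**Step 3**
Reactants: 3 1-(hydroxymethyl)-3,4-O-isopropylidenecyclohexane-1,3,4,5-tetrol
Product: 4 (3R,4S,5R)-3-hydroxy-4,5-(isopropylidenedioxy)cyclohexan-1-one
Conditions: NaIO4, H2O (pH 6), 0 °C → rt
Reagents that add atoms: none
Why: Malaprade periodate cleavage of the tertiary-OH/CH2OH glycol removes one carbon as formaldehyde and leaves the ring ketone.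

**Step 4**
Reactants: 4 (3R,4S,5R)-3-hydroxy-4,5-(isopropylidenedioxy)cyclohexan-1-one
Product: 6 (4S,5R)-4,5-(isopropylidenedioxy)cyclohex-2-en-1-one, via mesylate 5 (not isolated)
Conditions: MsCl, Et3N, CH2Cl2, 0 °C → rt
Reagents that add atoms: none
Why: O-Mesylation of the β-hydroxy ketone followed by E1cB elimination gives the conjugated enone, and the two acetonide stereocentres bought in quinic acid are kept.

**Step 5**
Reactants: 6 (4S,5R)-4,5-(isopropylidenedioxy)cyclohex-2-en-1-one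
Product: 9 (3R,4S,5R)-4,5-(isopropylidenedioxy)-3-methyl-2-methylidenecyclohexan-1-one, via Mannich base 7 (not isolated), via methiodide 8 (not isolated)
Conditions: Me2CuLi (from MeLi, CuI), Et2O, −78 → −30 °C; CH2=NMe2+ I−, THF, −78 °C → rt; then MeI, CH2Cl2, rt; then sat. aq NaHCO3, rt (crude intermediates carried on; 9 used at once)
Reagents that add atoms: lithium dimethylcuprate [Li+].C[Cu-]C; Eschenmoser's salt C=[N+](C)C.[I-]
Why: Gilman conjugate addition delivers methyl anti to the γ-acetonide oxygen (sets the 3R methyl centre), the regiospecific enolate is trapped in a Mannich reaction, and Hofmann-type elimination of the methiodide gives the α-methylene ketone without enolising toward the β-alkoxy side.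

**Step 6**
Reactants: 9 (3R,4S,5R)-4,5-(isopropylidenedioxy)-3-methyl-2-methylidenecyclohexan-1-one; 10 2-[(trimethylsilyl)methyl]allyl acetate
Product: 11 (5R,8R,9S,10R)-8,9-(isopropylidenedioxy)-10-methyl-2-methylidenespiro[4.5]decan-6-one
Conditions: Pd(OAc)2 (5 mol %), P(Oi-Pr)3 (30 mol %), THF, 65 °C
Reagents that add atoms: none
Why: In this Trost Pd–trimethylenemethane [3+2] cycloaddition the zwitterion adds to the exocyclic CH2 and the resulting C-enolate closes onto the π-allyl terminus anti to the adjacent pseudo-axial methyl, which sets the quaternary spiro centre (5R) with the ring-closure CH2 trans to the methyl.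

**Step 7**
Reactants: 11 (5R,8R,9S,10R)-8,9-(isopropylidenedioxy)-10-methyl-2-methylidenespiro[4.5]decan-6-one
Product: 13 (5R,9R,10R)-9-[(tert-butyldimethylsilyl)oxy]-10-methyl-2-methylidenespiro[4.5]dec-7-en-6-one, via hydroxy enone 12 (not isolated)
Conditions: DBU (0.3 equiv), CH2Cl2, 0 °C; then TBSCl, imidazole, DMAP (cat.), rt
Reagents that add atoms: tert-butyldimethylsilyl chloride CC(C)(C)[Si](C)(C)Cl
Why: E1cB elimination of the alkoxy group β to the ketone opens the acetonide (acetone is lost) to the γ-hydroxy enone, whose alcohol is silylated with its stereocentre untouched.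

**Step 8**
Reactants: 13 (5R,9R,10R)-9-[(tert-butyldimethylsilyl)oxy]-10-methyl-2-methylidenespiro[4.5]dec-7-en-6-one
Product: 14 (5R,7R,8S,9S,10R)-9-[(tert-butyldimethylsilyl)oxy]-7,8-epoxy-10-methyl-2-methylidenespiro[4.5]decan-6-one
Conditions: t-BuOOH (decane), DBU, CH2Cl2, 0 °C → rt
Reagents that add atoms: tert-butyl hydroperoxide CC(C)(C)OO
Why: In this Weitz–Scheffer nucleophilic epoxidation the peroxide adds to the enone β-carbon anti to the neighbouring bulky OTBS group, giving the trans-epoxy silyl ether that fixes the future allylic carbinol centre.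

**Step 9**
Reactants: 14 (5R,7R,8S,9S,10R)-9-[(tert-butyldimethylsilyl)oxy]-7,8-epoxy-10-methyl-2-methylidenespiro[4.5]decan-6-one
Product: 15 (5R,7R,8S,9S,10R)-9-[(tert-butyldimethylsilyl)oxy]-7,8-epoxy-10-methylspiro[4.5]decane-2,6-dione
Conditions: O3, CH2Cl2/MeOH, −78 °C; then Me2S, −78 °C → rt
Reagents that add atoms: ozone [O-][O+]=O
Why: Ozonolysis of the only C=C (the exocyclic methylene) with reductive work-up gives the cyclopentanone without touching any stereocentre.

**Step 10**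
Reactants: 15 (5R,7R,8S,9S,10R)-9-[(tert-butyldimethylsilyl)oxy]-7,8-epoxy-10-methylspiro[4.5]decane-2,6-dione; 16 methyl bromoacetate
Product: 17 methyl 2-[(3R,5R,7R,8S,9S,10R)-9-[(tert-butyldimethylsilyl)oxy]-7,8-epoxy-10-methyl-2,6-dioxospiro[4.5]decan-3-yl]acetate
Conditions: LDA (1.05 equiv), THF, −78 °C; then 16, DMPU, −78 → −40 °C
Reagents that add atoms: none
Why: Kinetic enolate alkylation occurs at the cyclopentanone α-CH2 remote from the spiro carbon (the epoxy ketone has no enolisable α′-H), and the electrophile enters syn to the flat C-6 carbonyl and anti to the CH(CH3) arm whose methyl shields the other face, setting the 3R centre.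

**Step 11**
Reactants: 17 methyl 2-[(3R,5R,7R,8S,9S,10R)-9-[(tert-butyldimethylsilyl)oxy]-7,8-epoxy-10-methyl-2,6-dioxospiro[4.5]decan-3-yl]acetate
Product: 19 (1R,3R,4S,5S,6R,3'aR,6'aR)-5-[(tert-butyldimethylsilyl)oxy]-3,4-epoxy-6-methylhexahydro-2'H-spiro[cyclohexane-1,5'-cyclopenta[b]furan]-2,2'-dione, via cis-hydroxy ester 18 (not isolated)
Conditions: L-Selectride (1.05 equiv), THF, −78 → 0 °C; then H2O
Reagents that add atoms: none
Why: The bulky hydride reduces the unhindered cyclopentanone anti to its α-substituent (the neopentyl epoxy ketone is too hindered), and the resulting cis-alkoxide lactonises onto the methyl ester to give the cis-fused γ-lactone.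

**Step 12**
Reactants: 19 (1R,3R,4S,5S,6R,3'aR,6'aR)-5-[(tert-butyldimethylsilyl)oxy]-3,4-epoxy-6-methylhexahydro-2'H-spiro[cyclohexane-1,5'-cyclopenta[b]furan]-2,2'-dione
Product: 20 (1R,3S,4S,5S,6R,3'aR,6'aR)-5-[(tert-butyldimethylsilyl)oxy]-3,4-epoxy-6-methyl-2-methylidenehexahydro-2'H-spiro[cyclohexane-1,5'-cyclopenta[b]furan]-2'-one
Conditions: Ph3PCH3Br, KOt-Bu, THF, 0 °C → rt
Reagents that add atoms: methyltriphenylphosphonium bromide C[P+](c1ccccc1)(c1ccccc1)c1ccccc1.[Br-]
Why: Wittig methylenation converts the remaining ketone (far more electrophilic than the lactone) into the vinyl epoxide with no change at any stereocentre.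

**Step 13**
Reactants: 20 (1R,3S,4S,5S,6R,3'aR,6'aR)-5-[(tert-butyldimethylsilyl)oxy]-3,4-epoxy-6-methyl-2-methylidenehexahydro-2'H-spiro[cyclohexane-1,5'-cyclopenta[b]furan]-2'-one
Product: 23 (1R,3S,4S,5S,6R,3'aR,6'aR)-5-[(tert-butyldimethylsilyl)oxy]-3,4-epoxy-6-methyl-2,3'-dimethylidenehexahydro-2'H-spiro[cyclohexane-1,5'-cyclopenta[b]furan]-2'-one, via Mannich base 21 (not isolated), via methiodide 22 (not isolated)
Conditions: LDA, THF, −78 °C; CH2=NMe2+ I−, −78 °C → rt; then MeI, THF/MeOH, rt; then sat. aq NaHCO3, CH2Cl2, rt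
Reagents that add atoms: Eschenmoser's salt C=[N+](C)C.[I-]
Why: Mannich reaction of the lactone enolate, N-methylation and Hofmann-type elimination give the α-methylene-γ-butyrolactone, and the transient α-stereocentre is destroyed.

**Step 14**
Reactants: 23 (1R,3S,4S,5S,6R,3'aR,6'aR)-5-[(tert-butyldimethylsilyl)oxy]-3,4-epoxy-6-methyl-2,3'-dimethylidenehexahydro-2'H-spiro[cyclohexane-1,5'-cyclopenta[b]furan]-2'-one; 24 angelic acid
Product: 26 [(1R,4S,5S,6R,3'aR,6'aR)-4,5-dihydroxy-6-methyl-3'-methylidene-2'-oxohexahydro-2'H-spiro[cyclohex-2-ene-1,5'-cyclopenta[b]furan]-2-yl]methyl (2Z)-2-methylbut-2-enoate (CNP0224912.1), via silyl ether angelate 25 (not isolated)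
Conditions: Pd(PPh3)4 (5 mol %), THF, 0 °C → rt; then HF·pyridine, pyridine/THF, 0 °C → rt
Reagents that add atoms: none
Why: In this Tsuji–Trost reaction Pd(0) ionises the allylic epoxide C–O bond and angelate attacks the unhindered exocyclic CH2 terminus of the π-allyl complex (1,4-addition), which creates the ring C=C and the primary angelate while the carbinol keeps the epoxide configuration, and HF·pyridine then removes the TBS group.

**Compound list**
1 | (−)-quinic acid, (1S,3R,4S,5R)-1,3,4,5-tetrahydroxycyclohexane-1-carboxylic acid | O=C(O)[C@]1(O)C[C@@H](O)[C@@H](O)[C@H](O)C1 | starting material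
2 | 3,4-O-isopropylidene-1,5-quinide (quinic acid 1,5-lactone 3,4-acetonide) | O=C1O[C@@H]2C[C@@]1(O)C[C@H]3OC(C)(C)O[C@@H]23 | intermediate
3 | 1-(hydroxymethyl)-3,4-O-isopropylidenecyclohexane-1,3,4,5-tetrol (quinic acid configuration) | OC[C@]1(O)C[C@H]2OC(C)(C)O[C@H]2[C@H](O)C1 | intermediate
4 | (3R,4S,5R)-3-hydroxy-4,5-(isopropylidenedioxy)cyclohexan-1-one | O=C1C[C@H]2OC(C)(C)O[C@H]2[C@H](O)C1 | intermediate
5 | 3-O-mesylate of 4 | O=C1C[C@H]2OC(C)(C)O[C@H]2[C@H](OS(C)(=O)=O)C1 | intermediate (not isolated)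
6 | (4S,5R)-4,5-(isopropylidenedioxy)cyclohex-2-en-1-one | O=C1C=C[C@@H]2OC(C)(C)O[C@@H]2C1 | intermediate
7 | (2S,3R,4S,5R)-2-[(dimethylamino)methyl]-4,5-(isopropylidenedioxy)-3-methylcyclohexan-1-one | CN(C)C[C@@H]1[C@@H](C)[C@@H]2OC(C)(C)O[C@@H]2CC1=O | intermediate (not isolated)
8 | N-methyl ammonium iodide of 7 | C[N+](C)(C)C[C@@H]1[C@@H](C)[C@@H]2OC(C)(C)O[C@@H]2CC1=O.[I-] | intermediate (not isolated)
9 | (3R,4S,5R)-4,5-(isopropylidenedioxy)-3-methyl-2-methylidenecyclohexan-1-one | C=C1[C@@H](C)[C@@H]2OC(C)(C)O[C@@H]2CC1=O | intermediate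
10 | 2-[(trimethylsilyl)methyl]allyl acetate | CC(=O)OCC(=C)C[Si](C)(C)C | starting material
11 | (5R,8R,9S,10R)-8,9-(isopropylidenedioxy)-10-methyl-2-methylidenespiro[4.5]decan-6-one | C=C1C[C@]2(CC1)[C@@H](C)[C@@H]3OC(C)(C)O[C@@H]3CC2=O | intermediate
12 | (5R,9R,10R)-9-hydroxy-10-methyl-2-methylidenespiro[4.5]dec-7-en-6-one | C=C1C[C@]2(CC1)[C@@H](C)[C@H](O)C=CC2=O | intermediate (not isolated)
13 | (5R,9R,10R)-9-[(tert-butyldimethylsilyl)oxy]-10-methyl-2-methylidenespiro[4.5]dec-7-en-6-one | C=C1C[C@]2(CC1)[C@@H](C)[C@H](O[Si](C)(C)C(C)(C)C)C=CC2=O | intermediate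
14 | (5R,7R,8S,9S,10R)-9-[(tert-butyldimethylsilyl)oxy]-7,8-epoxy-10-methyl-2-methylidenespiro[4.5]decan-6-one | C=C1C[C@]2(CC1)[C@@H](C)[C@H](O[Si](C)(C)C(C)(C)C)[C@H]3O[C@H]3C2=O | intermediate
15 | (5R,7R,8S,9S,10R)-9-[(tert-butyldimethylsilyl)oxy]-7,8-epoxy-10-methylspiro[4.5]decane-2,6-dione | O=C1C[C@]2(CC1)[C@@H](C)[C@H](O[Si](C)(C)C(C)(C)C)[C@H]3O[C@H]3C2=O | intermediate
16 | methyl bromoacetate | COC(=O)CBr | starting material
17 | methyl 2-[(3R,5R,7R,8S,9S,10R)-9-[(tert-butyldimethylsilyl)oxy]-7,8-epoxy-10-methyl-2,6-dioxospiro[4.5]decan-3-yl]acetate | O=C1C[C@]2(C[C@@H]1CC(=O)OC)[C@@H](C)[C@H](O[Si](C)(C)C(C)(C)C)[C@H]3O[C@H]3C2=O | intermediate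
18 | methyl 2-[(2R,3R,5R,7R,8S,9S,10R)-9-[(tert-butyldimethylsilyl)oxy]-7,8-epoxy-2-hydroxy-10-methyl-6-oxospiro[4.5]decan-3-yl]acetate | O[C@@H]1C[C@]2(C[C@@H]1CC(=O)OC)[C@@H](C)[C@H](O[Si](C)(C)C(C)(C)C)[C@H]3O[C@H]3C2=O | intermediate (not isolated)
19 | (1R,3R,4S,5S,6R,3'aR,6'aR)-5-[(tert-butyldimethylsilyl)oxy]-3,4-epoxy-6-methylhexahydro-2'H-spiro[cyclohexane-1,5'-cyclopenta[b]furan]-2,2'-dione | O=C1O[C@@H]2C[C@]3(C[C@@H]2C1)[C@@H](C)[C@H](O[Si](C)(C)C(C)(C)C)[C@H]4O[C@H]4C3=O | intermediate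
20 | (1R,3S,4S,5S,6R,3'aR,6'aR)-5-[(tert-butyldimethylsilyl)oxy]-3,4-epoxy-6-methyl-2-methylidenehexahydro-2'H-spiro[cyclohexane-1,5'-cyclopenta[b]furan]-2'-one | O=C1O[C@@H]2C[C@]3(C[C@@H]2C1)[C@@H](C)[C@H](O[Si](C)(C)C(C)(C)C)[C@H]4O[C@H]4C3=C | intermediate
21 | 3'-[(dimethylamino)methyl] derivative of 20 (C-3' epimers) | CN(C)CC1C(=O)O[C@@H]2C[C@]3(C[C@H]12)[C@@H](C)[C@H](O[Si](C)(C)C(C)(C)C)[C@H]4O[C@H]4C3=C | intermediate (not isolated)
22 | N-methyl ammonium iodide of 21 | C[N+](C)(C)CC1C(=O)O[C@@H]2C[C@]3(C[C@H]12)[C@@H](C)[C@H](O[Si](C)(C)C(C)(C)C)[C@H]4O[C@H]4C3=C.[I-] | intermediate (not isolated)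
23 | (1R,3S,4S,5S,6R,3'aR,6'aR)-5-[(tert-butyldimethylsilyl)oxy]-3,4-epoxy-6-methyl-2,3'-dimethylidenehexahydro-2'H-spiro[cyclohexane-1,5'-cyclopenta[b]furan]-2'-one | C=C1C(=O)O[C@@H]2C[C@]3(C[C@H]12)[C@@H](C)[C@H](O[Si](C)(C)C(C)(C)C)[C@H]4O[C@H]4C3=C | intermediate
24 | angelic acid, (2Z)-2-methylbut-2-enoic acid | C/C=C(/C)C(=O)O | starting material
25 | [(1R,4S,5S,6R,3'aR,6'aR)-5-[(tert-butyldimethylsilyl)oxy]-4-hydroxy-6-methyl-3'-methylidene-2'-oxohexahydro-2'H-spiro[cyclohex-2-ene-1,5'-cyclopenta[b]furan]-2-yl]methyl (2Z)-2-methylbut-2-enoate | C=C1C(=O)O[C@@H]2C[C@@]3(C[C@H]12)C(COC(=O)/C(C)=C\C)=C[C@H](O)[C@@H](O[Si](C)(C)C(C)(C)C)[C@@H]3C | intermediate (not isolated)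
26 | [(1R,4S,5S,6R,3'aR,6'aR)-4,5-dihydroxy-6-methyl-3'-methylidene-2'-oxohexahydro-2'H-spiro[cyclohex-2-ene-1,5'-cyclopenta[b]furan]-2-yl]methyl (2Z)-2-methylbut-2-enoate (CNP0224912.1) | C=C1C(=O)O[C@@H]2C[C@@]3(C[C@H]12)C(COC(=O)/C(C)=C\C)=C[C@H](O)[C@@H](O)[C@@H]3C | target

**Step count and risks**
Total step count: 14. Longest linear sequence: 14 steps, from (−)-quinic acid (compounds 10, 16 and 24 are bought).

The three steps most likely to fail:

Step 6 (Pd–TMM cycloaddition). Enone 9 can dimerise by hetero-Diels–Alder reaction or isomerise at 65 °C, and the face selectivity at the spiro carbon rests on the adjacent methyl group alone. The fallback sets out from 9 and 10 and builds the same two bonds stepwise and cold. A Hosomi–Sakurai conjugate allylation (TiCl4, CH2Cl2, −78 °C, then TMSCl/Et3N to silylate the regiodefined enolate) gives the silyl enol ether allylic acetate F1. An intramolecular Tsuji–Trost C-allylation (Pd(PPh3)4, THF, rt) then closes the five-membered ring, and the route is rejoined at 11.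

Step 10 (alkylation at C-3 of the cyclopentanone). The face selectivity is a 1,3-relay from the spiro centre and could be low or reversed, and over-alkylation is possible.

Step 14 (Pd-catalysed opening with angelic acid). The hindered, weakly nucleophilic unsaturated acid may react slowly, which allows β-hydride elimination of the π-allyl complex, 1,2-attack, or Z→E isomerisation to the tiglate. The fallback sets out from 23. The vinyl epoxide is opened with acetic acid under the same Pd(0) catalysis to give the allylic acetate F2. A lipase (CAL-B, pH 7 buffer) hydrolyses the acetate to the primary allylic alcohol F3. The primary hydroxyl is then acylated selectively with the mixed anhydride of angelic acid and 2,4,6-trichlorobenzoyl chloride (Et3N, then DMAP, toluene). The route is rejoined at 25, which is desilylated with HF·pyridine as in step 14.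

**Further compounds**
F1 | step 6 | 4-[(3aS,4R,7aR)-2,2,4-trimethyl-6-(trimethylsilyloxy)-3a,4,7,7a-tetrahydro-1,3-benzodioxol-5-yl]-2-methylidenebutyl acetate | CC(=O)OCC(=C)CCC1=C(O[Si](C)(C)C)C[C@H]2OC(C)(C)O[C@H]2[C@@H]1C
F2 | step 14 | [(1R,4S,5S,6R,3'aR,6'aR)-5-[(tert-butyldimethylsilyl)oxy]-4-hydroxy-6-methyl-3'-methylidene-2'-oxohexahydro-2'H-spiro[cyclohex-2-ene-1,5'-cyclopenta[b]furan]-2-yl]methyl acetate | C=C1C(=O)O[C@@H]2C[C@@]3(C[C@H]12)C(COC(C)=O)=C[C@H](O)[C@@H](O[Si](C)(C)C(C)(C)C)[C@@H]3C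
F3 | step 14 | (1R,4S,5S,6R,3'aR,6'aR)-5-[(tert-butyldimethylsilyl)oxy]-4-hydroxy-2-(hydroxymethyl)-6-methyl-3'-methylidenehexahydro-2'H-spiro[cyclohex-2-ene-1,5'-cyclopenta[b]furan]-2'-one | C=C1C(=O)O[C@@H]2C[C@@]3(C[C@H]12)C(CO)=C[C@H](O)[C@@H](O[Si](C)(C)C(C)(C)C)[C@@H]3C
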